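Whether to leave this flask past its time is a decision about one fork, where a molecule of electrophile meets either nucleophile or target.

| setting | alpha | beta | delta | flask |
|---|---|---|---|---|
| electrophile | 10 mM | 15 mM | 20 mM | 20 mM |
| nucleophile | 1 equiv | 1 equiv | 2 equiv | 1.00 equiv |
| free base | 2 equiv | 2 equiv | 2 equiv | 2.00 equiv |
| remark | run made earlier | run made earlier | run made earlier |  |
| time |  |  |  | 4.0 h |

- alpha (time / h: electrophile / %, target / %, side product / %): 0.200: 58.4, 40.6, 1.9; 0.333: 51.4, 45.8, 2.9; 0.417: 48.9, 47.3, 3.5; 0.667: 44.6, 49.6, 5.9; 1.00: 40.7, 50.5, 8.4; 1.50: 35.8, 51.0, 13.4; 2.50: 29.1, 50.6, 20.1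
- beta (time / h: electrophile / %, target / %, side product / %): 0.133: 58.2, 40.6, 2.0; 0.333: 47.3, 48.0, 4.4; 0.667: 40.7, 49.8, 8.7; 1.00: 36.8, 50.3, 13.3; 1.33: 33.5, 49.7, 16.7; 2.00: 27.8, 49.0, 23.0; 2.50: 24.5, 48.6, 26.6
- delta (time / h: electrophile / %, target / %, side product / %): 0.500: 6.4, 89.3, 5.1; 1.00: 2.0, 91.7, 6.8; 1.33: 0.8, 92.0, 6.8; 2.00: 0, 92.6, 7.3; 2.50: 0.2, 92.4, 7.6

(each reading ± 0.3 percentage points)

- in percentages every species weighs as the electrophile in it: one side product counts as two
- candidate steps: electrophile + nucleophile -> acid set free + target; nucleophile + acid set free <-> protonated nucleophile; acid set free + free base <-> salt of the base; electrophile + target -> side product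
- the reaction counts as stopped when no species that holds the electrophile changes by six tenths of a point or more over the second half of the time

- at 4.0 h, what has stopped the reaction, if anything has (the free base has run out first / all of the electrophile has reacted / it is still moving)
- how much of the electrophile has reacted by 4.0 h
- how much target there is at 4.0 h, in percent of the electrophile charged
- how much side product there is at 4.0 h, in percent of the electrophile charged
- amount of target if the flask were left three thousand times as long, in percent of the electrophile charged

In the first instants electrophile meets nucleophile and target forms: alpha has 40.6% by 0.200 h. Acid set free then takes a second nucleophile as protonated nucleophile, a reading supported by alpha stalling near half while delta, with twice the equivalents of nucleophile at 20 mM of electrophile, reaches 92.6%.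

In the middle, free base returns a trickle of nucleophile and target meets electrophile. One side product counts as two, so half its gain is electrophile lost to target. What remains of the electrophile lost made target. Beta gives 1.36 from 0.333 h to 1.00 h, then 0.850 up to 2.50 h: this is the fork ratio, electrophile lost making target per electrophile lost consuming it, and in beta it is lower in the later window.

Dose, c(electrophile) times time, serves as a rough clock: alpha and beta both read 40.7% of electrophile at dose 36.0 M·s, but 35.8% against 36.8% at dose 54.0 M·s, so their curves lie close without coinciding. Between beta's windows, at mean doses 31.2 M·s and 85.4 M·s, the ratio falls by 1.60, and the square root of the dose ratio is 1.65. My reckoning takes that root.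

Toward the end, the flask passes beta's last dose, 135 M·s, on its way to 288 M·s, and on the rough clock the root puts its ratio there at 0.559. Beta's tail loses electrophile to target at 0.164 L mol⁻¹ min⁻¹, which with the fork leaves 12.8% electrophile. That is a fall of 12 percentage points over roughly the second half, so the flask is still moving. I reckon target 45.3% and side product 41.7%.

The forecast, on the ground that “alpha, beta and the flask share one curve in concentration × time”, says it is still moving, conversion 87%, target 45.2%, side product 41.6% and, left long, target 39.6%.

The flask gives it is still moving, conversion 85.9%, target 43.2%, side product 42.7% and, left long, target 36.6%.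

    electrophile + nucleophile → acid set free + target (k = 9.83 L mol⁻¹ min⁻¹)
    nucleophile + acid set free ⇌ protonated nucleophile, settled at all times (K = 19900 L mol⁻¹)
    acid set free + free base ⇌ salt of the base, settled at all times (K = 29.9 L mol⁻¹)
    electrophile + target → side product (k = 0.350 L mol⁻¹ min⁻¹)

From 2.00 h to 4.00 h the flask loses 10 points of electrophile, and the fork ratio 0.559 takes target from 47.1% to 44.3%, against 43.2% found. The same flask read at 6.0 h reaches dose 432 M·s, where the root puts the ratio at 0.418. Electrophile falls further to 8.69%, so target should stand at 41.0%; that flask holds 40.8%.

The numbers in the tables are simulated with made-up constants; scatter was added.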